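At early times Saturday's flask, the very flask asked about, is still being fed: at 0.500 h about 37.5% of the starting material has gone in, and the three readings add up to 40.0% of the charge, so they account for what has entered.

common to all: starting material 0.30 M (fed, over 80 min)
- Saturday's: reagent 0.90 M; second substrate 0.30 M; the very flask that is asked about, followed so far
- flask: reagent 0.900 M; second substrate 0.300 M; time 12 h

- Saturday's (time / h: starting material / %, target / %, isomer of the product / %): 0.500: 28, 12, 0; 0.833: 38, 20, 4; 1.50: 41, 48, 15; 3.00: 13, 67, 22; 6.00: 7, 69, 25

(scatter of a reading: 1.5 percentage points)

- what was read earlier has a scatter of 1.5 percentage points, one standard deviation
- the reaction counts as stopped when no species that holds the starting material changes by six tenths of a point or more over the second half of the time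
- percentages count the whole charge, also what has not yet gone in

- at 12 h, what has stopped the reaction, if anything has (all of the starting material has reacted / forward and back rates have come level / the reagent has run out first / it is still moving)
- part of the starting material gone at 12 h
- the target standing at 12 h, as a percentage of the starting material charged
- the isomer of the product standing at 12 h, as a percentage of the starting material charged

The feed ends at 1.3 h, and the starting material then falls from 41% to 13% in 1.50 h. The same first-order pace over the next 3.00 h would leave 1.31%, yet 7% stands there, more than that pace allows. So the flask appears to be heading for a level, and one number can describe that level.

The readings at 6.00 h give 13.4 for the standing ratio, the target and the isomer of the product together divided by the starting material beside them. It is a reaction quotient with the reagent folded in. A ratio of one is the symmetric case, the zero of this scale, with the charge shared equally between the two sides. Saturday's value lies far above that, and the ratio over one plus the ratio gives 93.1% gone.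

One number is not quite enough. It rests on a small reading with a scatter of 1.5 percentage points, and at 3.00 h it stood at about half this value. It also cannot split the products, which needs a second ratio, target to isomer: 3.05, then 2.76. My reckoning keeps the 6.00 h readings for 12 h, which takes the level as reached by then, and so stands at 93.1% gone, 69% target and 25% isomer.

The forecast's answer is that forward and back rates have come level, with 93% gone (91% to 97%), 69% target (66% to 72%) and 24% isomer (22% to 27%), its isomer lying 1 point below my reckoning: “So I read this as a reversible reaction at equilibrium.”

At 12 h the flask shows that forward and back rates have come level, with 95.7% gone, 71.5% target and 24.3% isomer, each inside the forecast's range.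

    starting material + reagent ⇌ target (K = 31.0 M⁻¹, k = 0.0290 M⁻¹ min⁻¹)
    second substrate + reagent ⇌ second product (K = 0.570 M⁻¹, k = 0.0560 M⁻¹ min⁻¹)
    target ⇌ isomer of the product (K = 0.340, k = 0.0230 min⁻¹)

The flask's standing ratio at 12.0 h is 22.5. The neighbour charged with 0.23 M of reagent stands at 1.52 at 12 h, with 39.7% starting material. In the flask itself, starting material goes from 4.60% at 6.00 h to 4.25% at 12.0 h, a move of 0.35 points. Left ten times as long, the flask shows 95.7% gone, 71.5% target and 24.3% isomer.

The numbers in the tables were computed for an exercise, noise included.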